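## The problem

The target 14 is a flavonol. Ring A is a benzene with all six positions substituted: methoxyls at C5, C6, C7 and C8, and the ring fusion at C4a and C8a. It is fused to a 4-pyranone ring C that carries a free hydroxyl at C3 and a 4-methoxyphenyl ring B at C2. There is no stereocenter, so the difficulty is one of constitution and chemoselectivity only.

Every bond made to ring A lies between two ortho substituents, and the C4 carbonyl sits next to the C5 methoxyl. Of the five oxygens on ring A, one must become the ring oxygen O1 while four stay methyl ethers. The C3 oxygen must end up free beside five methyl ethers, and a late selective demethylation cannot deliver this, because the C5 methoxyl peri to the carbonyl is the ether that Lewis acids cleave first. The pentaoxygenated ring is oxidised easily to quinones, and the pyranone opens under hot hydroxide, so strong oxidants and hot aqueous base should be avoided.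

The feature that opens the plan is C4. It is a lone carbonyl carbon between C4a and the two-carbon unit C3–C2, and the ring-A fragment it joins, a pentamethoxyphenyl group, has a mirror plane through C4a. C4 can therefore come from carbon monoxide placed between an aryl iodide and an arylalkyne, and either ortho methoxyl of the resulting ynone closes ring C to the same flavone. If that closure is run with an iodine electrophile, C3 receives a halogen that can be exchanged for hydroxyl without touching any methyl ether.

## Retrosynthesis

**14 to 11.** The C3–OH bond is cut and replaced by C3–I, giving 3-iodoflavone 11. An alkyne carbon cannot carry the hydroxyl through ring formation, and oxidising the C3–H of the parent flavone would cost a separate step. The iodide is a by-product of the ring closure chosen below, so it costs nothing. The forward step is iodine–magnesium exchange to the C3-magnesiated flavone 12, trapping as borate 13, and peroxide oxidation. It must trap 12 before the pyranone opens, and the oxidation must spare the electron-rich rings.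

**11 to 10.** The O1–C2 and C3–I bonds are cut and a methyl group is put back on O1, giving the acyclic ynone 10. Closing ring C through O1–C8a instead would need an aryl–oxygen bond formed at a hexasubstituted ring. Closing O1–C2 uses an oxygen that is already in place. The precursor 10 has no ring C, and its pentamethoxyphenyl group offers two equivalent ortho methoxyls. The forward reaction, with ICl, must close 6-endo and not 5-exo. The carbonyl and the 4-methoxyphenyl group both polarise the iodonium ion toward attack at the aryl-bearing carbon.

**10 to 7, 8 and 9.** The C4a–C4 and C4–C3 bonds are cut on either side of the carbonyl. This yields 1-iodo-2,3,4,5,6-pentamethoxybenzene 7, carbon monoxide 8 and 4-ethynylanisole 9. Acylating the alkyne with pentamethoxybenzoyl chloride would make only C4–C3 and would need the acid and its chloride first. The two-bond cut turns a 21-carbon skeleton into a symmetric iodide, a gas and a commercial alkyne. The forward reaction must insert CO before the alkyne is transferred.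

**7 to 5, 4 and 1.** The C–I bond of 7 is cut to give pentamethoxybenzene 5, whose single C–H lies between two methoxyls and is lithiated easily (via 6). The fifth methoxyl is cut at O–CH3 to give phenol 4. The C–OH bond of 4 is cut to give 1,2,3,4-tetramethoxybenzene 1, whose two ring hydrogens are equivalent, so ortho-lithiation (via 2), borate formation (3) and oxidation place the oxygen without ambiguity.

## Roads not taken

**Alternative 1:** Acylquinone oxa-Michael closure, cutting O1–C8a.
- Forward step: a hydroquinone is oxidised to the acylquinone A2, a 2-acyl-5,6-dimethoxybenzoquinone whose side chain is an α-benzyloxy 1,3-diketone. The enol oxygen adds to the only unsubstituted quinone carbon, and tautomerisation gives the 5,8-dihydroxyflavone A1. Double O-methylation and hydrogenolysis of the benzyl ether would finish.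
- Merits: the C3 oxygen is present from the start and is freed under neutral conditions. The quinone fixes the oxygen pattern of ring A, and the closure has only one site.
- Weak points: A2 is a doubly activated quinone that is reduced and oligomerised easily. It must be made by oxidising a hydroquinone that already carries an enolisable diketone, which the oxidant can also attack. The chelated C5 hydroxyl of A1 methylates slowly. The precursor needs a tetraoxygenated acetophenone with differentiated oxygens and a diketone synthesis, so the route is estimated at nine or more steps.
- Comparison: this road handles the C3 hydroxyl better than the chosen plan, whose last step (C–I to C–OH) is its least secure. The chosen plan offers six steps, stable intermediates throughout, and a convergent assembly in which no ring-A oxygen has to be told apart from another.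

**Alternative 2:** Propargyl Claisen and oxa-electrocyclization cascade, cutting C4–C4a with O1–C2 re-formed.
- Forward step: the aryl propargyl ether A4, derived from phenol 4, is heated. A [3,3] shift to the one free ortho carbon, enolisation, a 1,5-hydrogen shift and a six-electron oxa-electrocyclization give the racemic 2H-chromene A3.
- Merits: it starts from phenol 4, which the chosen route also passes through. The single free ortho position makes the rearrangement unambiguous, and ring C is formed with all its carbons without any metal.
- Weak points: A3 is at the wrong oxidation level at three atoms, since C4 is CH, C3 has no oxygen and C2 is sp3. Correcting this needs several oxidations on a molecule whose ring A is its most oxidisable part. Making A4 requires O-alkylation of a hindered phenol by a secondary electrophile that is benzylic, propargylic and para-methoxy-activated, so it ionises readily and can give C-alkylation or allenyl products. A3 is acid-labile and can open to an ortho-quinone methide.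
- Comparison: the C3=C4 alkene of A3 would allow both oxygens to be introduced in one dihydroxylation, which the chosen plan cannot match. The chosen plan brings C4 in at the carbonyl level from CO and needs no oxidation of the skeleton apart from the final borate oxidation.

**Alternative 3:** Symmetric tetramethoxybenzyne insertion, cutting O1–C8a, C4–C4a and O1–C2 together.
- Forward step: fluoride releases 3,4,5,6-tetramethoxybenzyne from the silyl triflate A6. The carboxylate of 3-(4-methoxyphenyl)propiolic acid A7 adds through oxygen, the aryl anion takes the acyl carbon, and the phenoxide closes ring C on the ynone to give the flavone A5. A5 is the same compound that the fallbacks below call F3.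
- Merits: three bonds and ring C form in one step. The symmetric aryne removes any regiochemical question, and no CO is needed.
- Weak points: A6 is a hexasubstituted ortho-silylaryl triflate that would take about four steps from phenol 4. Protonation of the aryl anion by the acid competes with acyl transfer and gives only an aryl ester. A5 has no handle at C3, so a separate C3 hydroxylation must follow.
- Comparison: in ring construction this road is shorter (one step against the two of coupling and iodocyclization). The chosen plan has a precursor, 7, that is reached in three standard steps, and its ring closure delivers the C3 iodide that leads to the hydroxyl, so the overall count favours it (six steps against seven or eight).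

Key step: step 4

Assumption: 1,2,3,4-tetramethoxybenzene 1 and 4-ethynylanisole 9 are taken as purchasable; the target has no stereocenter, so no configuration has to be set.

## Route

Step 1
Reactants: 1 1,2,3,4-tetramethoxybenzene
Product: 4 2,3,4,5-tetramethoxyphenol, via 2,3,4,5-tetramethoxyphenyllithium 2 (not isolated), via lithium aryltrimethoxyborate 3 (not isolated)
Conditions: n-BuLi, TMEDA, THF, 0 °C; B(OMe)3, −78 °C → rt; H2O2 (30% aq), AcOH, 0 °C → rt
Reagents that add atoms: hydrogen peroxide, OO
Why: Directed ortho-metalation removes one of the two equivalent ring hydrogens next to a methoxyl; the aryllithium is trapped as the borate, and peroxide oxidation (1,2-aryl shift from boron to oxygen) gives the phenol under mildly acidic conditions that limit quinone formation.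

Step 2
Reactants: 4 2,3,4,5-tetramethoxyphenol
Product: 5 pentamethoxybenzene
Conditions: MeI, K2CO3, acetone, reflux
Reagents that add atoms: iodomethane, CI
Why: Williamson O-methylation of the phenoxide; the electron-rich phenol is a good nucleophile and there is no competing site.

Step 3
Reactants: 5 pentamethoxybenzene
Product: 7 1-iodo-2,3,4,5,6-pentamethoxybenzene, via pentamethoxyphenyllithium 6 (not isolated)
Conditions: n-BuLi, THF, 0 °C; I2, THF, −78 °C → rt
Reagents that add atoms: iodine, II
Why: Directed ortho-metalation at the only C–H, which is acidified by two flanking methoxyls, followed by iodinolysis of the aryllithium; this avoids the electrophilic oxidants that could turn the pentaoxygenated ring into a quinone.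

Step 4
Reactants: 7 1-iodo-2,3,4,5,6-pentamethoxybenzene; 8 carbon monoxide; 9 4-ethynylanisole
Product: 10 3-(4-methoxyphenyl)-1-(2,3,4,5,6-pentamethoxyphenyl)prop-2-yn-1-one
Conditions: PdCl2(PPh3)2 (5 mol %), Et3N, CO (10 bar), THF, 50 °C, no copper salt
Reagents that add atoms: none
Why: This is a carbonylative Sonogashira coupling, a known three-component reaction of aryl iodides, CO and terminal alkynes. PdCl2(PPh3)2 is reduced in the flask to zerovalent palladium, which adds oxidatively to the C–I bond of 7. CO then inserts into the aryl–palladium bond of the divalent arylpalladium iodide and forms C4a–C4 as an aroylpalladium species. Alkyne 9 coordinates and is deprotonated by Et3N, and reductive elimination from the aroyl(alkynyl)palladium forms C4–C3 and returns zerovalent palladium. No ring is closed and no stereocenter is formed. The selectivity needed is carbonylative over direct alkynylation: the two ortho methoxyls slow alkynyl transfer to the arylpalladium and the electron-rich aryl group migrates quickly to CO. CO pressure and the absence of copper (no copper acetylide, no oxidative alkyne dimer) act in the same direction. Regiochemistry does not arise, because 7 has one C–I bond and a mirror plane, so 10 carries two equivalent ortho methoxyls for the later ring closure.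

Step 5
Reactants: 10 3-(4-methoxyphenyl)-1-(2,3,4,5,6-pentamethoxyphenyl)prop-2-yn-1-one
Product: 11 3-iodo-5,6,7,8-tetramethoxy-2-(4-methoxyphenyl)-4H-chromen-4-one
Conditions: ICl (1.5 equiv), CH2Cl2, −78 °C; aq Na2S2O3 work-up
Reagents that add atoms: iodine monochloride, ClI
Why: Electrophilic iodocyclization of an ortho-methoxyaryl ynone: ICl activates the triple bond, an ortho methoxyl oxygen attacks the aryl-bearing alkyne carbon in 6-endo-dig mode (positive charge stabilised by the 4-methoxyphenyl group), and chloride removes the methyl group from the oxonium ion by SN2 to give the 3-iodochromone. Ring A has no free position to iodinate, and the low temperature keeps ring B untouched.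

Step 6
Reactants: 11 3-iodo-5,6,7,8-tetramethoxy-2-(4-methoxyphenyl)-4H-chromen-4-one
Product: 14 3-hydroxy-5,6,7,8-tetramethoxy-2-(4-methoxyphenyl)-4H-chromen-4-one, via C3-magnesiated flavone 12 (not isolated), via C3 trimethoxyborate 13 (not isolated)
Conditions: iPrMgCl·LiCl, THF, −40 °C; B(OMe)3, −40 → 0 °C; H2O2 (30% aq), AcOH, 0 °C → rt
Reagents that add atoms: hydrogen peroxide, OO
Why: Iodine–magnesium exchange at the electron-poor C3–I bond is fast at low temperature and spares the hindered vinylogous-ester carbonyl. Borate trapping and peroxide oxidation then pass through the same C3-metalated flavone and borate that the established deprotonation–borate–peroxide hydroxylation of flavones uses, so the product is the flavonol with all five methyl ethers intact.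

## Compound list

1 | 1,2,3,4-tetramethoxybenzene | COc1ccc(OC)c(OC)c1OC | starting material
2 | (2,3,4,5-tetramethoxyphenyl)lithium | [Li]c1cc(OC)c(OC)c(OC)c1OC | intermediate
3 | lithium trimethoxy(2,3,4,5-tetramethoxyphenyl)borate | [Li+].CO[B-](OC)(OC)c1cc(OC)c(OC)c(OC)c1OC | intermediate
4 | 2,3,4,5-tetramethoxyphenol | Oc1cc(OC)c(OC)c(OC)c1OC | intermediate
5 | pentamethoxybenzene | COc1cc(OC)c(OC)c(OC)c1OC | intermediate
6 | (2,3,4,5,6-pentamethoxyphenyl)lithium | [Li]c1c(OC)c(OC)c(OC)c(OC)c1OC | intermediate
7 | 1-iodo-2,3,4,5,6-pentamethoxybenzene | COc1c(I)c(OC)c(OC)c(OC)c1OC | intermediate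
8 | carbon monoxide | [C-]#[O+] | starting material
9 | 4-ethynylanisole (1-ethynyl-4-methoxybenzene) | COc1ccc(C#C)cc1 | starting material
10 | 3-(4-methoxyphenyl)-1-(2,3,4,5,6-pentamethoxyphenyl)prop-2-yn-1-one | COc1ccc(C#CC(=O)c2c(OC)c(OC)c(OC)c(OC)c2OC)cc1 | intermediate
11 | 3-iodo-5,6,7,8-tetramethoxy-2-(4-methoxyphenyl)-4H-chromen-4-one | COc1ccc(-c2oc3c(OC)c(OC)c(OC)c(OC)c3c(=O)c2I)cc1 | intermediate
12 | [5,6,7,8-tetramethoxy-2-(4-methoxyphenyl)-4-oxo-4H-chromen-3-yl]magnesium chloride | COc1ccc(-c2oc3c(OC)c(OC)c(OC)c(OC)c3c(=O)c2[Mg]Cl)cc1 | intermediate
13 | chloromagnesium trimethoxy[5,6,7,8-tetramethoxy-2-(4-methoxyphenyl)-4-oxo-4H-chromen-3-yl]borate | COc1ccc(-c2oc3c(OC)c(OC)c(OC)c(OC)c3c(=O)c2[B-](OC)(OC)OC)cc1.[Mg+2].[Cl-] | intermediate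
14 | 3-hydroxy-5,6,7,8-tetramethoxy-2-(4-methoxyphenyl)-4H-chromen-4-one | COc1ccc(-c2oc3c(OC)c(OC)c(OC)c(OC)c3c(=O)c2O)cc1 | target

## Step count and risks

Total: 6 steps. Longest linear sequence: 6 steps (1 to 14). Alkyne 9 and carbon monoxide 8 enter at step 4.

**Step 4 (key step).** Oxidative addition of the hindered, electron-rich iodide may be slow under CO, which lowers the electron density at palladium. The alkyne could then be consumed by oligomerisation or by direct, CO-free coupling before the acylpalladium forms. The fallback makes the same ynone by carbonyl addition instead of catalysis. It sets out from 5 and 9. Alkyne 9 is deprotonated with n-BuLi and formylated with DMF to give 3-(4-methoxyphenyl)prop-2-ynal F1. Arene 5 is lithiated as in step 3 to 6, which adds to the aldehyde of F1 to give racemic 3-(4-methoxyphenyl)-1-(2,3,4,5,6-pentamethoxyphenyl)prop-2-yn-1-ol F2. Oxidation of this doubly activated carbinol with MnO2 in CH2Cl2 returns to the route at 10.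

**Step 6.** The magnesiated flavone 12 has its C–Mg bond anti to the C2–O1 bond and may open ring C by β-elimination of the phenoxide before the borate forms. Protonation to the deiodinated flavone, or addition of the Grignard reagent to the pyranone, could also compete. The fallback avoids any C3 carbanion and sets out from 11. Palladium-catalysed hydrodeiodination (Pd(OAc)2, PPh3, HCO2Na, DMF) gives 5,6,7,8-tetramethoxy-2-(4-methoxyphenyl)-4H-chromen-4-one F3. Dimethyldioxirane in acetone epoxidises the C2=C3 bond to the racemic flavone 2,3-epoxide F4 (1a-(4-methoxyphenyl)-3,4,5,6-tetramethoxy-1a,7a-dihydro-7H-oxireno[2,3-b]chromen-7-one). A trace of TsOH opens the epoxide and tautomerises it to the flavonol, returning to the route at 14.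

**Step 5.** ICl may add across the triple bond without ring closure if the doubly ortho-substituted aroyl group stays twisted away from the alkyne, or it may iodinate ring B ortho to its methoxyl. The fallback separates demethylation from ring closure and sets out from 10. BCl3 in CH2Cl2 removes the one methyl group chelated to the carbonyl and gives 1-(2-hydroxy-3,4,5,6-tetramethoxyphenyl)-3-(4-methoxyphenyl)prop-2-yn-1-one F5. K2CO3 in acetone closes the phenoxide onto the ynone by 6-endo oxa-Michael addition to 5,6,7,8-tetramethoxy-2-(4-methoxyphenyl)-4H-chromen-4-one F3. Epoxidation with dimethyldioxirane to the flavone 2,3-epoxide F4 and acid-catalysed opening, as above, reach the route again at 14.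

**Step 1.** The electron-rich phenol may be over-oxidised by peroxide toward a methoxyquinone, or metalation may be incomplete and leave 1 that is hard to separate. The fallback replaces metalation by electrophilic substitution and sets out from 1. Vilsmeier–Haack formylation (POCl3, DMF) gives 2,3,4,5-tetramethoxybenzaldehyde F6. Baeyer–Villiger oxidation with mCPBA gives 2,3,4,5-tetramethoxyphenyl formate F7. Saponification with KOH in aqueous methanol and acidification return to the route at 4.

## Further compounds

F1 | step 4 | 3-(4-methoxyphenyl)prop-2-ynal | COc1ccc(C#CC=O)cc1
F2 | step 4 | 3-(4-methoxyphenyl)-1-(2,3,4,5,6-pentamethoxyphenyl)prop-2-yn-1-ol (racemic) | COc1ccc(C#CC(O)c2c(OC)c(OC)c(OC)c(OC)c2OC)cc1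
F3 | step 6 | 5,6,7,8-tetramethoxy-2-(4-methoxyphenyl)-4H-chromen-4-one | COc1ccc(-c2cc(=O)c3c(OC)c(OC)c(OC)c(OC)c3o2)cc1
F4 | step 6 | 1a-(4-methoxyphenyl)-3,4,5,6-tetramethoxy-1a,7a-dihydro-7H-oxireno[2,3-b]chromen-7-one (racemic flavone 2,3-epoxide) | COc1ccc(C23OC2C(=O)c2c(OC)c(OC)c(OC)c(OC)c2O3)cc1
F5 | step 5 | 1-(2-hydroxy-3,4,5,6-tetramethoxyphenyl)-3-(4-methoxyphenyl)prop-2-yn-1-one | COc1ccc(C#CC(=O)c2c(O)c(OC)c(OC)c(OC)c2OC)cc1
F6 | step 1 | 2,3,4,5-tetramethoxybenzaldehyde | COc1cc(C=O)c(OC)c(OC)c1OC
F7 | step 1 | 2,3,4,5-tetramethoxyphenyl formate | COc1cc(OC=O)c(OC)c(OC)c1OC
A1 | alternative 1 | 3-(benzyloxy)-5,8-dihydroxy-6,7-dimethoxy-2-(4-methoxyphenyl)-4H-chromen-4-one | COc1ccc(-c2oc3c(O)c(OC)c(OC)c(O)c3c(=O)c2OCc2ccccc2)cc1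
A2 | alternative 1 | 2-(benzyloxy)-1-(4,5-dimethoxy-3,6-dioxocyclohexa-1,4-dien-1-yl)-3-(4-methoxyphenyl)propane-1,3-dione | COC1=C(OC)C(=O)C(C(=O)C(OCc2ccccc2)C(=O)c2ccc(OC)cc2)=CC1=O
A3 | alternative 2 | 5,6,7,8-tetramethoxy-2-(4-methoxyphenyl)-2H-chromene (racemic) | COc1ccc(C2C=Cc3c(OC)c(OC)c(OC)c(OC)c3O2)cc1
A4 | alternative 2 | 1,2,3,4-tetramethoxy-5-{[1-(4-methoxyphenyl)prop-2-yn-1-yl]oxy}benzene (racemic) | COc1ccc(C(C#C)Oc2cc(OC)c(OC)c(OC)c2OC)cc1
A5 | alternative 3 | 5,6,7,8-tetramethoxy-2-(4-methoxyphenyl)-4H-chromen-4-one | COc1ccc(-c2cc(=O)c3c(OC)c(OC)c(OC)c(OC)c3o2)cc1
A6 | alternative 3 | 3,4,5,6-tetramethoxy-2-(trimethylsilyl)phenyl trifluoromethanesulfonate | COc1c(OC)c(OC)c(OC)c([Si](C)(C)C)c1OS(=O)(=O)C(F)(F)F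
A7 | alternative 3 | 3-(4-methoxyphenyl)propiolic acid | COc1ccc(C#CC(=O)O)cc1
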